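**Retrosynthetic overview**
- The (E)-3-hydroxy-3-methylbut-1-enyl chain is attached last by a Heck reaction on an aryl bromide, because the tertiary allylic alcohol would not survive acid.
- The chromone C2=C3 bond comes from dehydration of a 3-aryl-3-hydroxychroman-4-one, with MOM removal in the same operation.
- Key bond C4–C3: an NHC-catalysed intramolecular crossed aldehyde–ketone benzoin reaction, in which the A-ring aldehyde carbon acts as an acyl anion equivalent and attacks the B-ring aryl ketone carbonyl.
- The benzoin substrate is made by Williamson etherification of a MOM-protected phloroglucinaldehyde with a B-ring phenacyl bromide, the latter prepared from 3',4'-dihydroxyacetophenone.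
- Rings A and B are bought; the pyranone ring is the only ring formed (closed in the benzoin step, unsaturated in the dehydration).

Assumption: the target has no stereocentre, so "single enantiomer" is read as the single (E)-alkene isomer drawn.

**Step 1**
Reactants: 1 2,4,6-trihydroxybenzaldehyde
Product: 2 2-hydroxy-4,6-bis(methoxymethoxy)benzaldehyde
Conditions: MOMCl (2.2 equiv), i-Pr2NEt (2.5 equiv), CH2Cl2, 0 °C → rt
Reagents that add atoms: chloromethyl methyl ether (MOMCl), COCCl
Why: O-alkylation (MOM protection) takes the 4-OH and one ortho-OH, while the remaining ortho-OH is held in a hydrogen bond to the aldehyde and stays free for step 6; no stereocentre.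

**Step 2**
Reactants: 3 1-(3,4-dihydroxyphenyl)ethanone
Product: 4 1-(3-bromo-4,5-dihydroxyphenyl)ethanone
Conditions: Br2 (1.0 equiv), AcOH, 15 °C → rt
Reagents that add atoms: bromine, BrBr
Why: Electrophilic aromatic bromination goes to the only position that is ortho to a hydroxyl and meta to the deactivating acetyl group (the same preference as in vanillin-type ketones), and the activated ring reacts much faster than the ketone enol.

**Step 3**
Reactants: 4 1-(3-bromo-4,5-dihydroxyphenyl)ethanone
Product: 5 1-(3-bromo-5-hydroxy-4-methoxyphenyl)ethanone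
Conditions: MeI (1.1 equiv), Li2CO3 (1.1 equiv), DMF, 45 °C
Reagents that add atoms: iodomethane, CI
Why: Regioselective Williamson methylation: the hydroxyl para to the acetyl group (and ortho to Br) is much the more acidic, so the weak base forms only that phenoxide and only it is methylated.

**Step 4**
Reactants: 5 1-(3-bromo-5-hydroxy-4-methoxyphenyl)ethanone
Product: 6 1-[3-bromo-4-methoxy-5-(methoxymethoxy)phenyl]ethanone
Conditions: MOMCl (1.3 equiv), i-Pr2NEt (1.5 equiv), CH2Cl2, 0 °C → rt
Reagents that add atoms: chloromethyl methyl ether (MOMCl), COCCl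
Why: MOM protection (O-alkylation) masks the B-ring phenol so that it cannot compete in the etherification of step 6, and it is removed together with the A-ring MOM groups in step 7.

**Step 5**
Reactants: 6 1-[3-bromo-4-methoxy-5-(methoxymethoxy)phenyl]ethanone
Product: 8 2-bromo-1-[3-bromo-4-methoxy-5-(methoxymethoxy)phenyl]ethanone, via TMS enol ether 7 (not isolated)
Conditions: LiHMDS (1.1 equiv), THF, −78 °C; TMSCl (1.2 equiv); then NBS (1.05 equiv), −78 → 0 °C; aq. NaHCO3
Reagents that add atoms: N-bromosuccinimide, O=C1CCC(=O)N1Br (Br of 8); chlorotrimethylsilane, C[Si](C)(C)Cl (Me3Si of 7 only)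
Why: Enolate silylation followed by electrophilic bromination of the silyl enol ether gives the phenacyl bromide without acid, so the MOM ether survives and the ring is not brominated.

**Step 6 (key step)**
Reactants: 2 2-hydroxy-4,6-bis(methoxymethoxy)benzaldehyde (1.05 equiv); 8 2-bromo-1-[3-bromo-4-methoxy-5-(methoxymethoxy)phenyl]ethanone
Product: 10 rac-3-[3-bromo-4-methoxy-5-(methoxymethoxy)phenyl]-3-hydroxy-5,7-bis(methoxymethoxy)-2,3-dihydro-4H-chromen-4-one, via keto-aldehyde ether 9 (not isolated)
Conditions: K2CO3 (1.5 equiv), MeCN, rt, 4 h; then 2-(pentafluorophenyl)-6,7-dihydro-5H-pyrrolo[2,1-c][1,2,4]triazol-2-ium tetrafluoroborate (20 mol%), same flask, Ar, rt → 40 °C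
Reagents that add atoms: none
Why: Williamson etherification of the free phenol with the phenacyl bromide is followed in the same flask by an NHC-catalysed intramolecular crossed aldehyde–ketone benzoin reaction, in which the carbene converts the aldehyde carbon into an acyl anion equivalent (Breslow intermediate) that attacks the aryl ketone carbonyl in a 6-exo closure, joining two carbonyl carbons as the C4–C3 bond; the new C3 carbinol centre is formed racemic with the achiral catalyst and is removed in step 7.

**Step 7**
Reactants: 10 rac-3-[3-bromo-4-methoxy-5-(methoxymethoxy)phenyl]-3-hydroxy-5,7-bis(methoxymethoxy)-2,3-dihydro-4H-chromen-4-one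
Product: 12 3-(3-bromo-5-hydroxy-4-methoxyphenyl)-5,7-dihydroxy-4H-chromen-4-one, via tris-MOM isoflavone 11 (not isolated)
Conditions: SOCl2 (1.5 equiv), pyridine (5 equiv), CH2Cl2, 0 °C → rt; evaporate; then 3 M HCl in MeOH, 55 °C
Reagents that add atoms: none
Why: E2 dehydration of the tertiary α-ketol through its chlorosulfite can only use the C2 hydrogens and so gives the conjugated chromone C2=C3 bond (erasing the C3 stereocentre), after which acid-catalysed acetal exchange with methanol removes the three MOM groups.

**Step 8**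
Reactants: 12 3-(3-bromo-5-hydroxy-4-methoxyphenyl)-5,7-dihydroxy-4H-chromen-4-one; 13 2-methylbut-3-en-2-ol (3 equiv)
Product: 14 5,7-dihydroxy-3-{3-hydroxy-5-[(1E)-3-hydroxy-3-methylbut-1-en-1-yl]-4-methoxyphenyl}-4H-chromen-4-one
Conditions: Pd(OAc)2 (5 mol%), [HP(t-Bu)3]BF4 (10 mol%), Cy2NMe (5 equiv), DMF, 90 °C, Ar
Reagents that add atoms: none
Why: Mizoroki–Heck reaction: syn carbopalladation at the terminal alkene carbon and syn β-hydride elimination give only the (E)-styrenyl alkene, and the tertiary carbinol has no hydrogen that would allow isomerisation to a ketone.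

**Compound list**
1 | 2,4,6-trihydroxybenzaldehyde | O=Cc1c(O)cc(O)cc1O | starting material
2 | 2-hydroxy-4,6-bis(methoxymethoxy)benzaldehyde | O=Cc1c(O)cc(OCOC)cc1OCOC | intermediate
3 | 1-(3,4-dihydroxyphenyl)ethanone | CC(=O)c1ccc(O)c(O)c1 | starting material
4 | 1-(3-bromo-4,5-dihydroxyphenyl)ethanone | CC(=O)c1cc(O)c(O)c(Br)c1 | intermediate
5 | 1-(3-bromo-5-hydroxy-4-methoxyphenyl)ethanone | CC(=O)c1cc(O)c(OC)c(Br)c1 | intermediate
6 | 1-[3-bromo-4-methoxy-5-(methoxymethoxy)phenyl]ethanone | CC(=O)c1cc(OCOC)c(OC)c(Br)c1 | intermediate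
7 | ({1-[3-bromo-4-methoxy-5-(methoxymethoxy)phenyl]ethenyl}oxy)trimethylsilane (not isolated) | C=C(O[Si](C)(C)C)c1cc(OCOC)c(OC)c(Br)c1 | intermediate
8 | 2-bromo-1-[3-bromo-4-methoxy-5-(methoxymethoxy)phenyl]ethanone | O=C(CBr)c1cc(OCOC)c(OC)c(Br)c1 | intermediate
9 | 2-{2-[3-bromo-4-methoxy-5-(methoxymethoxy)phenyl]-2-oxoethoxy}-4,6-bis(methoxymethoxy)benzaldehyde (not isolated) | O=Cc1c(OCOC)cc(OCOC)cc1OCC(=O)c1cc(OCOC)c(OC)c(Br)c1 | intermediate
10 | rac-3-[3-bromo-4-methoxy-5-(methoxymethoxy)phenyl]-3-hydroxy-5,7-bis(methoxymethoxy)-2,3-dihydro-4H-chromen-4-one (racemate) | O=C1c2c(OCOC)cc(OCOC)cc2OCC1(O)c1cc(OCOC)c(OC)c(Br)c1 | intermediate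
11 | 3-[3-bromo-4-methoxy-5-(methoxymethoxy)phenyl]-5,7-bis(methoxymethoxy)-4H-chromen-4-one (not isolated) | O=c1c(-c2cc(OCOC)c(OC)c(Br)c2)coc2cc(OCOC)cc(OCOC)c12 | intermediate
12 | 3-(3-bromo-5-hydroxy-4-methoxyphenyl)-5,7-dihydroxy-4H-chromen-4-one | O=c1c(-c2cc(O)c(OC)c(Br)c2)coc2cc(O)cc(O)c12 | intermediate
13 | 2-methylbut-3-en-2-ol | C=CC(C)(C)O | starting material
14 | 5,7-dihydroxy-3-{3-hydroxy-5-[(1E)-3-hydroxy-3-methylbut-1-en-1-yl]-4-methoxyphenyl}-4H-chromen-4-one | COc1c(O)cc(-c2coc3cc(O)cc(O)c3c2=O)cc1/C=C/C(C)(C)O | target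

**Step count and risks**
Total steps: 8. Longest linear sequence: 7 (steps 2–8, from 3 to 14).

The three steps most likely to fail:

Step 6. The aldehyde of 9 is hindered and electron-rich, so carbene addition is slow, and the acidic O–CH2–C(=O) group can instead undergo base-induced intramolecular aldol condensation to a 2-aroylbenzofuran. Isolating 9 and using a catalytic amine base are condition changes to try first. The fallback builds the pyranone ring from the B-ring ketone instead. It sets out from 6: Willgerodt–Kindler reaction (S8, morpholine, 130 °C) gives 2-[3-bromo-4-methoxy-5-(methoxymethoxy)phenyl]-1-(morpholin-4-yl)ethanethione F1. Hydrolysis with KOH in aqueous EtOH gives 2-[3-bromo-4-methoxy-5-(methoxymethoxy)phenyl]acetic acid F2. Friedel–Crafts acylation of commercial phloroglucinol with F2 in BF3·OEt2 at 85 °C (the MOM group is lost) gives 2-(3-bromo-5-hydroxy-4-methoxyphenyl)-1-(2,4,6-trihydroxyphenyl)ethanone F3. Adding DMF and MsCl to the same solution closes the ring, and the route is rejoined at 12, before step 8.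

Step 7. The chlorosulfite of the tertiary α-ketol may give chloride substitution or α-ketol rearrangement instead of elimination; Burgess reagent is the condition change to try first. The fallback replaces dehydration by deoxygenation and dehydrogenation. It sets out from 10: SmI2 in THF/MeOH at −78 °C removes the α-hydroxyl to give rac-3-[3-bromo-4-methoxy-5-(methoxymethoxy)phenyl]-5,7-bis(methoxymethoxy)-2,3-dihydro-4H-chromen-4-one F4. DDQ in refluxing dioxane then dehydrogenates C2–C3, and the route is rejoined at 11, which is deprotected with HCl/MeOH as in step 7.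

Step 8. The aryl bromide is electron-rich and ortho-substituted, and three free phenols are present, so oxidative addition may be slow and the catalyst may be sequestered. The fallback replaces the Heck reaction by a Suzuki–Miyaura coupling. It sets out from 12: Cp2Zr(H)Cl-catalysed syn-hydroboration of commercial 2-methylbut-3-yn-2-ol with pinacolborane gives (E)-2-methyl-4-(4,4,5,5-tetramethyl-1,3,2-dioxaborolan-2-yl)but-3-en-2-ol F5. Coupling of F5 with 12 (Pd(dppf)Cl2, K2CO3, dioxane/H2O, 80 °C) gives the target 14 directly, with the E geometry fixed by the hydroboration.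

**Further compounds**
F1 | step 6 | 2-[3-bromo-4-methoxy-5-(methoxymethoxy)phenyl]-1-(morpholin-4-yl)ethanethione | S=C(Cc1cc(OCOC)c(OC)c(Br)c1)N1CCOCC1
F2 | step 6 | 2-[3-bromo-4-methoxy-5-(methoxymethoxy)phenyl]acetic acid | OC(=O)Cc1cc(OCOC)c(OC)c(Br)c1
F3 | step 6 | 2-(3-bromo-5-hydroxy-4-methoxyphenyl)-1-(2,4,6-trihydroxyphenyl)ethanone | O=C(Cc1cc(O)c(OC)c(Br)c1)c1c(O)cc(O)cc1O
F4 | step 7 | rac-3-[3-bromo-4-methoxy-5-(methoxymethoxy)phenyl]-5,7-bis(methoxymethoxy)-2,3-dihydro-4H-chromen-4-one | O=C1c2c(OCOC)cc(OCOC)cc2OCC1c1cc(OCOC)c(OC)c(Br)c1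
F5 | step 8 | (E)-2-methyl-4-(4,4,5,5-tetramethyl-1,3,2-dioxaborolan-2-yl)but-3-en-2-ol | CC(C)(O)/C=C/B1OC(C)(C)C(C)(C)O1
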